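**Retrosynthetic overview**

- The target is reached from its C1 lactol by esterification; the lactol comes from a 1-O-(prop-1-enyl) bicycle by neutral cleavage of that spectator enol ether.
- The strategy rests on the C3=C4–C5=C6 dienol ether that runs through the dihydropyran ring (C1, O2, C3, C4, C5, C9) and the cyclopentene ring (C5, C6, C7, C8, C9). It is the 1,3-diene that an enyne-metathesis relay leaves when a C4≡C5 alkyne is flanked by a C6 vinyl group and an O2 enol ether.
- Both rings are therefore closed in one operation from an acyclic dienyne bis(prop-1-enyl) acetal: the cyclopentene first (C5=C6), then the dihydropyran (C3=C4). Each enol ether carries a terminal methyl group so that the catalyst loads at the C6 vinyl group.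
- The acetal comes from a C1 aldehyde, unmasked by ozonolysis of an isobutenyl group on C9. C7 is set by chelation-controlled vinyl addition; C8 and C9 by asymmetric epoxidation of a 2-substituted dienol and alkynylalane opening at C9.
- The dienol comes from triethyl phosphonoacetate, formaldehyde and 3-methylbut-2-enal.

Key step: step 16

Remark: iridoid numbering is used throughout (C1 acetal carbon, O2, C3, C4 bearing C11, C5, C6, C7, C8 bearing C10, C9), and the C1 hemiacetal 24 is assumed to rest mainly as the 1β-anomer (OH cis to H-9), as related iridoid hemiacetals do.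

**Route**

Step 1
Reactants: 1 triethyl phosphonoacetate; 2 3-methylbut-2-enal
Product: 4 ethyl (2E)-2-(hydroxymethyl)-5-methylhexa-2,4-dienoate, via hydroxymethyl phosphonate 3 (not isolated)
Conditions: (CH2O)n (1 equiv), K2CO3 (cat.), H2O–THF, rt; then 2, K2CO3 (2 equiv), 0 °C to rt
Reagents that add atoms: formaldehyde (as paraformaldehyde), C=O
Why: Base-mediated hydroxymethylation of the phosphonoacetate followed by Horner–Wadsworth–Emmons olefination of the α-branched phosphonate should give mainly the E ester (ester trans to the dienyl chain), which places the future C7 carbon trans and the future C10 carbon cis to the alkenyl group on C9.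

Step 2
Reactants: 4 ethyl (2E)-2-(hydroxymethyl)-5-methylhexa-2,4-dienoate
Product: 5 ethyl (2E)-2-({[tert-butyl(dimethyl)silyl]oxy}methyl)-5-methylhexa-2,4-dienoate
Conditions: t-BuMe2SiCl, imidazole, CH2Cl2, 0 °C to rt
Reagents that add atoms: tert-butyldimethylsilyl chloride, CC(C)(C)[Si](C)(C)Cl
Why: Standard silylation of a primary allylic alcohol differentiates the C10 oxygen from the C7 carbon before the ester is reduced.

Step 3
Reactants: 5 ethyl (2E)-2-({[tert-butyl(dimethyl)silyl]oxy}methyl)-5-methylhexa-2,4-dienoate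
Product: 6 (2Z)-2-({[tert-butyl(dimethyl)silyl]oxy}methyl)-5-methylhexa-2,4-dien-1-ol
Conditions: i-Bu2AlH (2.2 equiv), CH2Cl2, −78 °C; aq. KNa tartrate (KNaC4H4O6)
Reagents that add atoms: none
Why: 1,2-Reduction of an α,β-unsaturated ester with i-Bu2AlH gives the allylic alcohol without touching the diene geometry.

Step 4
Reactants: 6 (2Z)-2-({[tert-butyl(dimethyl)silyl]oxy}methyl)-5-methylhexa-2,4-dien-1-ol
Product: 7 [(2R,3S)-2-({[tert-butyl(dimethyl)silyl]oxy}methyl)-3-(2-methylprop-1-en-1-yl)oxiran-2-yl]methanol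
Conditions: Ti(OiPr)4 (10 mol%), L-(+)-diisopropyl tartrate (12 mol%), t-BuOOH, 4 Å molecular sieves, CH2Cl2, −20 °C
Reagents that add atoms: tert-butyl hydroperoxide, CC(C)(C)OO
Why: Katsuki–Sharpless asymmetric epoxidation acts only on the hydroxyl-directed C8=C9 alkene of the dienol, and the L-(+)-tartrate should deliver oxygen to the face that gives the (2R,3S) oxirane, which fixes C8.

Step 5
Reactants: 8 propargyl alcohol
Product: 9 1-methoxy-4-[(prop-2-yn-1-yloxy)methyl]benzene
Conditions: NaH, 4-methoxybenzyl chloride, Bu4NI (cat.), THF, 0 °C to rt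
Reagents that add atoms: 4-methoxybenzyl chloride, COc1ccc(CCl)cc1
Why: Williamson etherification protects the future C11 oxygen as an ether that survives organometallic steps and is removed oxidatively.

Step 6
Reactants: 7 [(2R,3S)-2-({[tert-butyl(dimethyl)silyl]oxy}methyl)-3-(2-methylprop-1-en-1-yl)oxiran-2-yl]methanol; 9 1-methoxy-4-[(prop-2-yn-1-yloxy)methyl]benzene
Product: 12 (2R,3S)-2-({[tert-butyl(dimethyl)silyl]oxy}methyl)-6-[(4-methoxybenzyl)oxy]-3-(2-methylprop-1-en-1-yl)hex-4-yne-1,2-diol, via lithium acetylide 10 (not isolated), via diethylalkynylalane 11 (not isolated)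
Conditions: 9 (4 equiv), n-BuLi, toluene, −78 to 0 °C; Et2AlCl, 0 °C; then 7, toluene, 0 °C to rt; aq. KNa tartrate (KNaC4H4O6)
Reagents that add atoms: none
Why: Alkynylalane opening of a 2,3-epoxy alcohol occurs at C3, here the allylic C9 and the only carbon open to backside attack since C8 is fully substituted, so the alkyne should enter with inversion and set C9 while C8 keeps its oxygen.

Step 7
Reactants: 12 (2R,3S)-2-({[tert-butyl(dimethyl)silyl]oxy}methyl)-6-[(4-methoxybenzyl)oxy]-3-(2-methylprop-1-en-1-yl)hex-4-yne-1,2-diol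
Product: 13 (2S,3S)-2-({[tert-butyl(dimethyl)silyl]oxy}methyl)-2-hydroxy-6-[(4-methoxybenzyl)oxy]-3-(2-methylprop-1-en-1-yl)hex-4-ynal
Conditions: SO3·pyridine, DMSO, i-Pr2NEt, CH2Cl2, 0 °C
Reagents that add atoms: none
Why: Parikh–Doering oxidation converts the primary alcohol into the aldehyde without glycol cleavage and leaves the tertiary alcohol alone; the aldehyde has no α-hydrogen and cannot epimerize.

Step 8
Reactants: 13 (2S,3S)-2-({[tert-butyl(dimethyl)silyl]oxy}methyl)-2-hydroxy-6-[(4-methoxybenzyl)oxy]-3-(2-methylprop-1-en-1-yl)hex-4-ynal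
Product: 14 (3R,4S,5S)-4-({[tert-butyl(dimethyl)silyl]oxy}methyl)-8-[(4-methoxybenzyl)oxy]-5-(2-methylprop-1-en-1-yl)oct-1-en-6-yne-3,4-diol
Conditions: CH2=CHMgBr (4 equiv), THF–CH2Cl2, −78 °C; aq. NH4Cl
Reagents that add atoms: vinylmagnesium bromide, C=C[Mg]Br
Why: Grignard addition under Cram chelate control: the magnesium alkoxide of the C8 hydroxyl binds the aldehyde oxygen, and the vinyl group should attack from the side of the CH2OSi arm, anti to the branched C9, which sets C7 as R.

Step 9
Reactants: 14 (3R,4S,5S)-4-({[tert-butyl(dimethyl)silyl]oxy}methyl)-8-[(4-methoxybenzyl)oxy]-5-(2-methylprop-1-en-1-yl)oct-1-en-6-yne-3,4-diol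
Product: 15 (3R,4S,5S)-4-(hydroxymethyl)-8-[(4-methoxybenzyl)oxy]-5-(2-methylprop-1-en-1-yl)oct-1-en-6-yne-3,4-diol
Conditions: Bu4NF, THF, 0 °C
Reagents that add atoms: none
Why: Fluoride desilylation frees the C10 hydroxyl so that the C7 and C10 oxygens can receive the same acyl group in one step.

Step 10
Reactants: 15 (3R,4S,5S)-4-(hydroxymethyl)-8-[(4-methoxybenzyl)oxy]-5-(2-methylprop-1-en-1-yl)oct-1-en-6-yne-3,4-diol
Product: 16 (3R,4S,5S)-4-hydroxy-8-[(4-methoxybenzyl)oxy]-4-{[(3-methylbutanoyl)oxy]methyl}-5-(2-methylprop-1-en-1-yl)oct-1-en-6-yn-3-yl 3-methylbutanoate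
Conditions: (i-BuCO)2O (2.5 equiv), Et3N, DMAP (cat.), CH2Cl2, 0 °C to rt
Reagents that add atoms: 3-methylbutanoic anhydride, CC(C)CC(=O)OC(=O)CC(C)C
Why: DMAP-catalysed acylation esterifies the secondary C7 and primary C10 hydroxyls, while the hindered tertiary C8 hydroxyl should stay free.

Step 11
Reactants: 16 (3R,4S,5S)-4-hydroxy-8-[(4-methoxybenzyl)oxy]-4-{[(3-methylbutanoyl)oxy]methyl}-5-(2-methylprop-1-en-1-yl)oct-1-en-6-yn-3-yl 3-methylbutanoate
Product: 17 (3R,4S,5S)-4,8-dihydroxy-4-{[(3-methylbutanoyl)oxy]methyl}-5-(2-methylprop-1-en-1-yl)oct-1-en-6-yn-3-yl 3-methylbutanoate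
Conditions: DDQ, CH2Cl2–pH 7 buffer (10:1), 0 °C
Reagents that add atoms: none
Why: Oxidative cleavage of the 4-methoxybenzyl ether frees the propargylic C11 hydroxyl without affecting the esters or the alkenes.

Step 12
Reactants: 17 (3R,4S,5S)-4,8-dihydroxy-4-{[(3-methylbutanoyl)oxy]methyl}-5-(2-methylprop-1-en-1-yl)oct-1-en-6-yn-3-yl 3-methylbutanoate
Product: 18 (3R,4S,5S)-8-(acetyloxy)-4-hydroxy-4-{[(3-methylbutanoyl)oxy]methyl}-5-(2-methylprop-1-en-1-yl)oct-1-en-6-yn-3-yl 3-methylbutanoate
Conditions: Ac2O (1.2 equiv), pyridine, DMAP (cat.), CH2Cl2, 0 °C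
Reagents that add atoms: acetic anhydride, CC(=O)OC(C)=O
Why: Acetylation of the unhindered primary propargylic alcohol installs the C11 acetate; the tertiary alcohol does not react at 0 °C.

Step 13
Reactants: 18 (3R,4S,5S)-8-(acetyloxy)-4-hydroxy-4-{[(3-methylbutanoyl)oxy]methyl}-5-(2-methylprop-1-en-1-yl)oct-1-en-6-yn-3-yl 3-methylbutanoate
Product: 20 (2S,3S,4R)-2-[3-(acetyloxy)prop-1-yn-1-yl]-3-hydroxy-4-[(3-methylbutanoyl)oxy]-3-{[(3-methylbutanoyl)oxy]methyl}hex-5-enal (C1 aldehyde), via ozonide 19 (not isolated)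
Conditions: O3, CH2Cl2, −78 °C, Sudan Red 7B as end-point indicator; then PPh3, −78 °C to rt
Reagents that add atoms: ozone, [O-][O+]=O
Why: Ozonolysis with reductive work-up should select the electron-rich trisubstituted isobutenyl alkene over the acyloxy-deactivated terminal vinyl group and the alkyne, unmasking C1 as the aldehyde under neutral conditions that spare the α-alkynyl centre C9.

Step 14
Reactants: 20 (2S,3S,4R)-2-[3-(acetyloxy)prop-1-yn-1-yl]-3-hydroxy-4-[(3-methylbutanoyl)oxy]-3-{[(3-methylbutanoyl)oxy]methyl}hex-5-enal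
Product: 21 diallyl acetal of 20, (7R,8S,9S)
Conditions: CH2=CHCH2OSiMe3 (2.5 equiv), Me3SiOTf (5 mol%), CH2Cl2, −78 °C; pyridine, then aq. NaHCO3
Reagents that add atoms: allyloxytrimethylsilane, C=CCO[Si](C)(C)C
Why: Silyl-triflate-catalysed acetalization with an alkoxysilane (Noyori acetalization) converts the crude aldehyde at −78 °C, where enolization towards C9 and retro-aldol cleavage should not compete.

Step 15
Reactants: 21 diallyl acetal, (7R,8S,9S)
Product: 22 di[(E)-prop-1-en-1-yl] acetal, (7R,8S,9S): the acyclic dienyne bis(enol ether) acetal carrying the C7, C10 and C11 esters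
Conditions: [Ir(cod)(PMePh2)2]PF6 (3 mol%, activated with H2, then degassed), THF, rt
Reagents that add atoms: none
Why: Cationic iridium-catalysed double-bond migration of allyl acetals gives (E)-prop-1-enyl ethers under neutral conditions; the unhindered O-allyl groups should isomerize well ahead of the C6 vinyl group, whose allylic hydrogen sits next to a fully substituted carbon.

Step 16
Reactants: 22 di[(E)-prop-1-en-1-yl] acetal, (7R,8S,9S)
Product: 23 1-O-[(E)-prop-1-enyl] bicycle: (7R,8S,9S)-11-acetoxy-8-hydroxy-7,10-bis(3-methylbutanoyloxy)-1β-[(E)-prop-1-enyloxy]-iridoid 3,5-diene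
Conditions: second-generation Grubbs catalyst RuCl2(=CHPh)(H2IMes)(PCy3) (10 mol%), toluene (0.002 M), 70 °C, argon sparge
Reagents that add atoms: none
Why: Proposed new method: the ruthenium benzylidene should load at the only monosubstituted alkene, the C6 vinyl group; the C6 alkylidene adds across the C5≡C4 alkyne with C6–C5 bond formation (exo-mode ring-closing enyne metathesis, cyclopentene ring C5–C6–C7–C8–C9), cycloreversion places the metal on C4, and this vinylcarbene closes the six-membered ring (C1–O2–C3–C4–C5–C9) by ring-closing metathesis onto the oxygen-bound carbon of one propenyl ether, forming C3=C4 and releasing an ethylidene that re-enters the cycle with loss of propene. The closest known reaction types are the tandem ring-closing metathesis of dienynes to fused bicyclic 1,3-dienes, where an internal alkene is used to fix the site of initiation, and the ring-closing metathesis of olefinic enol ethers to cyclic enol ethers; their combination on a bis(enol ether) acetal is not known. The step needs initiation at C6 and not at an enol ether, which would lead by five-membered closure onto C5 to a furan-fused isomer; the 1,2-disubstituted propenyl ethers should load far more slowly than the terminal vinyl group, and high dilution with argon sparging suppresses intermolecular events. C1 becomes a stereocentre by selection between the two diastereotopic propenyloxy groups; the C9 and C8 centres should favour the closure that leaves the spectator group cis to H-9 and away from the C10 acyloxymethyl arm, and this selectivity is not critical because C1 can re-equilibrate at the lactol stage. The esters, the free tertiary alcohol and the propargylic acetate are compatible with the neutral catalyst, so the acid-labile dienol ether is formed last.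

Step 17
Reactants: 23 1-O-[(E)-prop-1-enyl] bicycle
Product: 24 C1 lactol: (7R,8S,9S)-11-acetoxy-1β,8-dihydroxy-7,10-bis(3-methylbutanoyloxy)-iridoid 3,5-diene
Conditions: HgCl2 (1.1 equiv), HgO (1.1 equiv), acetone–H2O (10:1), 0 °C
Reagents that add atoms: none
Why: Mercury-assisted hydrolysis of an anomeric prop-1-enyl ether (oxymercuration of the enol ether and collapse of the hemiacetal) runs at neutral pH; the less hindered propenyl ether should react ahead of the trisubstituted, conjugated ring dienol ether, and the C1–O bond is not broken.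

Step 18
Reactants: 25 3-hydroxy-3-methylbutanoic acid
Product: 26 3-(acetyloxy)-3-methylbutanoic acid
Conditions: Ac2O, Et3N, DMAP (cat.), CH2Cl2, rt; then aq. NaHCO3, acidify
Reagents that add atoms: acetic anhydride, CC(=O)OC(C)=O
Why: DMAP-catalysed acetylation of the tertiary alcohol, with hydrolysis of the mixed anhydride on work-up, gives the side-chain acid.

Step 19
Reactants: 24 C1 lactol; 26 3-(acetyloxy)-3-methylbutanoic acid
Product: 28 CNP0331701.2, via O-acylisourea 27 (not isolated)
Conditions: DCC, DMAP (cat.), CH2Cl2, −20 to 0 °C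
Reagents that add atoms: none
Why: Steglich esterification acylates the lactol oxygen with retention at C1, so the 1β-lactol should give the 1β-ester of the target; the low temperature limits ring opening of the lactol and loss of acetate from the activated β-acetoxy acid.

**Compound list**

1 | triethyl phosphonoacetate | CCOC(=O)CP(=O)(OCC)OCC | starting material
2 | 3-methylbut-2-enal | CC(C)=CC=O | starting material
3 | ethyl 2-(diethoxyphosphoryl)-3-hydroxypropanoate | CCOC(=O)C(CO)P(=O)(OCC)OCC | intermediate (not isolated)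
4 | ethyl (2E)-2-(hydroxymethyl)-5-methylhexa-2,4-dienoate | CCOC(=O)/C(CO)=C/C=C(C)C | intermediate
5 | ethyl (2E)-2-({[tert-butyl(dimethyl)silyl]oxy}methyl)-5-methylhexa-2,4-dienoate | CCOC(=O)/C(CO[Si](C)(C)C(C)(C)C)=C/C=C(C)C | intermediate
6 | (2Z)-2-({[tert-butyl(dimethyl)silyl]oxy}methyl)-5-methylhexa-2,4-dien-1-ol | OC/C(CO[Si](C)(C)C(C)(C)C)=C/C=C(C)C | intermediate
7 | [(2R,3S)-2-({[tert-butyl(dimethyl)silyl]oxy}methyl)-3-(2-methylprop-1-en-1-yl)oxiran-2-yl]methanol | OC[C@]1(CO[Si](C)(C)C(C)(C)C)O[C@H]1C=C(C)C | intermediate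
8 | propargyl alcohol | C#CCO | starting material
9 | 1-methoxy-4-[(prop-2-yn-1-yloxy)methyl]benzene | C#CCOCc1ccc(OC)cc1 | intermediate
10 | lithium 3-[(4-methoxybenzyl)oxy]prop-1-yn-1-ide | [Li]C#CCOCc1ccc(OC)cc1 | intermediate (not isolated)
11 | diethyl{3-[(4-methoxybenzyl)oxy]prop-1-yn-1-yl}aluminium | CC[Al](CC)C#CCOCc1ccc(OC)cc1 | intermediate (not isolated)
12 | (2R,3S)-2-({[tert-butyl(dimethyl)silyl]oxy}methyl)-6-[(4-methoxybenzyl)oxy]-3-(2-methylprop-1-en-1-yl)hex-4-yne-1,2-diol | CC(C)=C[C@@H](C#CCOCc1ccc(OC)cc1)[C@](O)(CO[Si](C)(C)C(C)(C)C)CO | intermediate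
13 | (2S,3S)-2-({[tert-butyl(dimethyl)silyl]oxy}methyl)-2-hydroxy-6-[(4-methoxybenzyl)oxy]-3-(2-methylprop-1-en-1-yl)hex-4-ynal | CC(C)=C[C@@H](C#CCOCc1ccc(OC)cc1)[C@](O)(CO[Si](C)(C)C(C)(C)C)C=O | intermediate
14 | (3R,4S,5S)-4-({[tert-butyl(dimethyl)silyl]oxy}methyl)-8-[(4-methoxybenzyl)oxy]-5-(2-methylprop-1-en-1-yl)oct-1-en-6-yne-3,4-diol | CC(C)=C[C@@H](C#CCOCc1ccc(OC)cc1)[C@](O)(CO[Si](C)(C)C(C)(C)C)[C@H](O)C=C | intermediate
15 | (3R,4S,5S)-4-(hydroxymethyl)-8-[(4-methoxybenzyl)oxy]-5-(2-methylprop-1-en-1-yl)oct-1-en-6-yne-3,4-diol | CC(C)=C[C@@H](C#CCOCc1ccc(OC)cc1)[C@](O)(CO)[C@H](O)C=C | intermediate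
16 | (3R,4S,5S)-4-hydroxy-8-[(4-methoxybenzyl)oxy]-4-{[(3-methylbutanoyl)oxy]methyl}-5-(2-methylprop-1-en-1-yl)oct-1-en-6-yn-3-yl 3-methylbutanoate | CC(C)=C[C@@H](C#CCOCc1ccc(OC)cc1)[C@](O)(COC(=O)CC(C)C)[C@H](OC(=O)CC(C)C)C=C | intermediate
17 | (3R,4S,5S)-4,8-dihydroxy-4-{[(3-methylbutanoyl)oxy]methyl}-5-(2-methylprop-1-en-1-yl)oct-1-en-6-yn-3-yl 3-methylbutanoate | CC(C)=C[C@@H](C#CCO)[C@](O)(COC(=O)CC(C)C)[C@H](OC(=O)CC(C)C)C=C | intermediate
18 | (3R,4S,5S)-8-(acetyloxy)-4-hydroxy-4-{[(3-methylbutanoyl)oxy]methyl}-5-(2-methylprop-1-en-1-yl)oct-1-en-6-yn-3-yl 3-methylbutanoate | CC(C)=C[C@@H](C#CCOC(C)=O)[C@](O)(COC(=O)CC(C)C)[C@H](OC(=O)CC(C)C)C=C | intermediate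
19 | secondary ozonide of 18 (5,5-dimethyl-1,2,4-trioxolan-3-yl group on C9; ozonide carbon not defined) | CC1(C)OOC(O1)[C@@H](C#CCOC(C)=O)[C@](O)(COC(=O)CC(C)C)[C@H](OC(=O)CC(C)C)C=C | intermediate (not isolated)
20 | (2S,3S,4R)-2-[3-(acetyloxy)prop-1-yn-1-yl]-3-hydroxy-4-[(3-methylbutanoyl)oxy]-3-{[(3-methylbutanoyl)oxy]methyl}hex-5-enal | O=C[C@@H](C#CCOC(C)=O)[C@](O)(COC(=O)CC(C)C)[C@H](OC(=O)CC(C)C)C=C | intermediate
21 | diallyl acetal of 20, (7R,8S,9S) | C=CCOC(OCC=C)[C@@H](C#CCOC(C)=O)[C@](O)(COC(=O)CC(C)C)[C@H](OC(=O)CC(C)C)C=C | intermediate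
22 | di[(E)-prop-1-en-1-yl] acetal of 20, (7R,8S,9S); metathesis precursor | C/C=C/OC(O/C=C/C)[C@@H](C#CCOC(C)=O)[C@](O)(COC(=O)CC(C)C)[C@H](OC(=O)CC(C)C)C=C | intermediate
23 | 1-O-[(E)-prop-1-enyl] analogue of the target, 1β (cis to H-9), (7R,8S,9S); metathesis product | CC(=O)OCC1=CO[C@@H](O/C=C/C)[C@H]2C1=C[C@@H](OC(=O)CC(C)C)[C@@]2(O)COC(=O)CC(C)C | intermediate
24 | C1 lactol, 1β-OH anomer drawn, (7R,8S,9S) | CC(=O)OCC1=CO[C@@H](O)[C@H]2C1=C[C@@H](OC(=O)CC(C)C)[C@@]2(O)COC(=O)CC(C)C | intermediate
25 | 3-hydroxy-3-methylbutanoic acid | CC(C)(O)CC(O)=O | starting material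
26 | 3-(acetyloxy)-3-methylbutanoic acid | CC(=O)OC(C)(C)CC(O)=O | intermediate
27 | O-[3-(acetyloxy)-3-methylbutanoyl]-N,N'-dicyclohexylisourea | CC(=O)OC(C)(C)CC(=O)OC(=NC1CCCCC1)NC1CCCCC1 | intermediate (not isolated)
28 | CNP0331701.2, (1S,7R,8S,9S) in iridoid numbering | CC(=O)OCC1=CO[C@@H](OC(=O)CC(C)(C)OC(C)=O)[C@H]2C1=C[C@@H](OC(=O)CC(C)C)[C@@]2(O)COC(=O)CC(C)C | target

**Totals**

Total step count: 19. Longest linear sequence: 17 steps (steps 1–4, 6–17 and 19).

**Steps most likely to fail**

Step 16. The catalyst may load on an enol ether in place of the C6 vinyl group, or the sequence may stop after the first ring closure. The fallback runs from 22 back to 23 as two known metatheses. First, 22 undergoes ring-closing enyne metathesis alone, under ethene (1 atm) with the second-generation Grubbs catalyst in CH2Cl2 at room temperature; the ethene-derived methylidene caps the C4 carbene and should give the monocyclic triene F1 (cyclopentene C5=C6 with a C4(=CH2)CH2OAc arm and the dipropenyl acetal intact). F1 is then closed by ring-closing metathesis of its 1,1-disubstituted diene terminus with one propenyl ether (second-generation Hoveyda–Grubbs catalyst RuCl2(=CH-C6H4-2-OiPr)(H2IMes), dilute toluene, 80 °C, argon sparge), which forms C3=C4 with loss of propene and rejoins the route at 23.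

Step 15. The double-bond migration may stall through binding of the alkyne to iridium, or be unselective through migration of the C6 vinyl group. The fallback runs from 20 back to 24 and makes terminal vinyl ethers by elimination in place of isomerization. Aldehyde 20 is acetalized with 2-(phenylselanyl)ethanol (PPTS, 4 Å molecular sieves, CH2Cl2) to the bis[2-(phenylselanyl)ethyl] acetal F2. NaIO4/NaHCO3 in aqueous MeOH–THF oxidizes both selenides to the bis-selenoxide F3, which on warming in toluene with i-Pr2NH should undergo twofold syn-elimination to the divinyl acetal F4. Tandem metathesis as in step 16, with the catalyst added slowly to the hot dilute solution, then gives the 1-O-vinyl bicycle F5 with loss of ethene. HgCl2/HgO as in step 17 removes the spectator vinyl group and rejoins the route at 24.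

Step 8. Facial selectivity may be poor in the addition to an aldehyde whose α-carbon is fully substituted. The fallback runs from 14, taken as a mixture of C7 epimers, back to 14 under reagent control. The mixture is oxidized (Dess–Martin periodinane, NaHCO3, CH2Cl2) to the vinyl ketone F6. Corey–Bakshi–Shibata reduction with the (S)-2-methyl-oxazaborolidine and BH3·SMe2 (THF, −40 °C), which treats the fully substituted C8 as the large group, should return the (7R)-alcohol 14.

**Further compounds**

F1 | step 16 | monocyclic triene: (7R,8S,9S)-cyclopentene (C5=C6) with C4(=CH2)CH2OAc arm and di[(E)-prop-1-enyl] acetal at C1 | C/C=C/OC(O/C=C/C)[C@H]1C(C(=C)COC(C)=O)=C[C@@H](OC(=O)CC(C)C)[C@@]1(O)COC(=O)CC(C)C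
F2 | step 15 | bis[2-(phenylselanyl)ethyl] acetal of 20 | C(C[Se]c1ccccc1)OC(OCC[Se]c1ccccc1)[C@@H](C#CCOC(C)=O)[C@](O)(COC(=O)CC(C)C)[C@H](OC(=O)CC(C)C)C=C
F3 | step 15 | bis-selenoxide of F2 | O=[Se](CCOC(OCC[Se](=O)c1ccccc1)[C@@H](C#CCOC(C)=O)[C@](O)(COC(=O)CC(C)C)[C@H](OC(=O)CC(C)C)C=C)c1ccccc1
F4 | step 15 | divinyl acetal of 20 | C=COC(OC=C)[C@@H](C#CCOC(C)=O)[C@](O)(COC(=O)CC(C)C)[C@H](OC(=O)CC(C)C)C=C
F5 | step 15 | 1-O-vinyl analogue of the target, 1β | CC(=O)OCC1=CO[C@@H](OC=C)[C@H]2C1=C[C@@H](OC(=O)CC(C)C)[C@@]2(O)COC(=O)CC(C)C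
F6 | step 8 | (4S,5S)-4-({[tert-butyl(dimethyl)silyl]oxy}methyl)-4-hydroxy-8-[(4-methoxybenzyl)oxy]-5-(2-methylprop-1-en-1-yl)oct-1-en-6-yn-3-one | CC(C)=C[C@@H](C#CCOCc1ccc(OC)cc1)[C@](O)(CO[Si](C)(C)C(C)(C)C)C(=O)C=C
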